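## Analysis of the target

Target 25 is the 4-hydroxy-3-methoxybenzoate of a daucane allylic alcohol: a bicyclo[5.3.0]decadiene in which a cyclopentene (C1–C5) and a cycloheptene (C1, C5, C6, C7, C8, C9, C10) share the C1–C5 bond. Daucane numbering is used throughout: C1 is the quaternary fusion carbon carrying methyl C15, C2 and C3 are the cyclopentene methylenes, C4 carries the isopropyl group, C5 is the second fusion carbon, C6, C7 and C10 are ring methylenes, C8 carries the oxygenated carbon C14, and C9 is the vinylic CH. C1 (R) is the only stereocentre, an all-carbon quaternary centre with no heteroatom nearby, so the task is absolute stereocontrol with nothing to relay it from. Both alkenes have fixed positions: C4=C5 is tetrasubstituted and lies on the ring fusion, and C8=C9 is trisubstituted and makes the ester allylic. The sensitive groups are the free phenol, the allylic ester (ionisation, allylic transposition, cleavage by bases and hydrides) and the tetrasubstituted alkene, which strong acid can move or push into cationic rearrangement next to the quaternary carbon. The difficulties are therefore the quaternary centre, the seven-membered ring and the placement of two alkenes that are not conjugated to anything that could guide them. The plan rests on reading C1, C5, C6, C8, C9 and C10 as the six ring carbons of a 4-methylcyclohexa-2,5-dienone in which C5 and C10 are the β-carbons of two enantiotopic enone arms, with C2–C3–C4 as a tether ending in an aldehyde at C4. C4 can then attack C5 as an acyl anion, and C7 is inserted afterwards.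

## Retrosynthetic reasoning

**C14–O ester bond.** Target 25 is cut into allylic alcohol 23 and vanillic acid 24. This is the only heteroatom bond between two fragments of very different character, and cutting it last keeps the phenol and the labile allylic ester out of all earlier chemistry. The forward reaction must acylate a primary allylic alcohol with an acid that carries a free phenol. A Mitsunobu esterification does this through the far more acidic carboxyl group, so 24 enters unprotected.

**C4–isopropyl bond and the C4=C5 alkene.** Alcohol 23 comes from methyl ester 22 by hydride reduction, so C14 travels as an ester while organometallic and acidic steps are run. In 22 the C4–isopropyl bond is cut to give tertiary alcohol 21 and then keto ester 20. A carbonyl at C4 is the natural handle: it accepts an isopropyl nucleophile, and loss of the hydroxyl with the C5 hydrogen places the alkene on the ring fusion. The forward steps need a nucleophile that adds to a hindered, enolisable cyclopentanone without touching the ester, and a dehydration that settles on the tetrasubstituted alkene.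

**C8–C14 bond.** Keto ester 20 is the unmasked form of ketal ester 19, whose ester carbon is removed to give enol triflate 18 and, behind it, cycloheptenone 16. The cut is made here because the enone alkene C9=C10 of 16 is a regiochemical memory: conjugate reduction leaves the enolate double bond at C8=C9 and nowhere else. Carbonylation of the triflate then attaches C14 at the right oxidation level.

**C6–C7 and C7–C8 bonds (one-carbon ring enlargement).** Cycloheptenone 16 is contracted to cyclohexenone ketal 11 by removing C7. In the forward sense this passes through silyl dienol ether 13, cyclopropane 14 and chloride 15. C7 is chosen as the inserted carbon because C6 is the only enolisable position of 11: the γ-carbon C1 is quaternary and C4 is masked. The enol ether, and with it the cyclopropane, can therefore only form across C6–C8. Ketal 11 is the C4-protected form of dione 10. The protection is needed because C4 would otherwise compete in every enolate step.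

**C4–C5 bond (key disconnection).** Dione 10 is opened to aldehyde 9. Cutting C4–C5 turns the bicycle into a symmetrical dienone whose two enone arms are enantiotopic, so the quaternary centre is created by choosing one arm, and the same event closes the cyclopentanone. No other single cut of 10 gives an achiral precursor. The forward reaction has to reverse the polarity of the aldehyde carbon and deliver it to one arm only, which a chiral N-heterocyclic carbene catalyst does in an intramolecular Stetter reaction.

**Precursor.** Aldehyde 9 is traced to dienone 7 by regenerating a trisubstituted alkene from the aldehyde (forward: ozonolysis). Dienone 7 goes back to enone 5 (forward: dehydrogenation), and 5 to aldehyde 1 and enone 2 by a Robinson annulation. Aldehyde 1 already holds the methyl-bearing carbon, the three-carbon tether and a masked aldehyde, so the precursor is reached in three steps and the risk of the route sits in the key step.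

## Alternatives that were turned down

**Alternative 1:** Cyclopropane as a latent angular methyl group.
- Disconnection: the C1–C15 bond, with the seven-membered ring left for a later closure from two side chains.
- Forward key step: a zinc carbenoid, held by the zinc alkoxide of the C4 carbinol of cyclopentenol A2, transfers a methylene to the tetrasubstituted C1=C5 alkene on the hydroxyl face. This gives cyclopropyl carbinol A1, in which C15 is bonded to both C1 and C5.
- For: hydroxyl-directed cyclopropanation is among the most dependable stereocontrolled reactions. After oxidation at C4, reductive opening of the cyclopropyl ketone should cleave the external C5–C15 bond and reveal the angular methyl group and the C4=C5 enolate in one operation. The tetrasubstituted alkene is then placed by enolate triflation and cross-coupling. On this point the alternative is stronger than the chosen route, whose step 14 relies on a thermodynamic preference.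
- Against: the key step builds no ring and only one skeletal bond. The absolute configuration is not created in it and must be secured beforehand by an enantioselective preparation of the carbinol of A2. A2 itself, with two chains that differ only in length and carry the same silyl ether, needs several steps. The seven-membered ring must still be closed by an aldol condensation of a dialdehyde in which either aldehyde can act as the enol component, and both modes give a seven-membered ring.
- Comparison: more steps are spent around the key step and the hardest ring is left to an ambiguous closure. Step 4 of the chosen route creates the quaternary centre catalytically from an achiral precursor and closes a ring in the same event.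

**Alternative 2:** Vinylcarbenoid (4+3) annulation.
- Disconnection: C7–C8 and C1–C10. The cycloheptadiene is cut into the four-carbon diene C1=C5–C6=C7 of vinylcyclopentenone A5 and the three-carbon unit C8–C10 of vinyldiazoacetate A4, which carries C14 as its ester.
- Forward key step: a chiral dirhodium tetracarboxylate decomposes A4. The vinylcarbenoid cyclopropanates the vinyl group of A5, and the cis-divinylcyclopropane undergoes Cope rearrangement to bicyclic dienone ester A3.
- For: it is highly convergent. The seven-membered ring, two C–C bonds, the quaternary centre and C14 at the ester oxidation level arise in one step. A3 is only a few steps from 25: conjugate reduction of the C4 enone gives the C4=C5 enolate regiospecifically, followed by triflation, isopropyl coupling, ester reduction and acylation. In step count and in the placement of C4=C5 it is clearly stronger than the chosen route.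
- Against: the reacting vinyl group of A5 is conjugated to the ketone and electron-poor, whereas the rhodium vinylcarbenoid is electrophilic and performs best on electron-rich alkenes. The Cope step must form C1–C10 at a fully substituted alkene carbon through a crowded boat transition state. The unsubstituted A4 is prone to electrocyclise to a pyrazole. The induction at C1 depends on an enantioselective cyclopropanation of a substrate type outside the usual range.
- Comparison: the chosen route is longer, but its stereodefining step has close precedent on the same substrate class, and the ring closure itself is well established in racemic form.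

**Alternative 3:** Pauson–Khand closure of both rings.
- Disconnection: C1–C5, C2–C3 and C3–C4. Both rings are cut at once back to acyclic dienyne A7, with C3 supplied as carbon monoxide A8.
- Forward key step: a rhodium carbonyl catalyst carrying a chiral bisphosphine unites the isopropyl-substituted alkyne (C4, C5), the 1,1-disubstituted alkene (C1, C2) and A8 in an intramolecular Pauson–Khand reaction that gives bicyclic dienone A6.
- For: convergency is maximal. Both rings, three bonds and the quaternary centre form in one step, the isopropyl group and the C4=C5 alkene are in place from the outset, and C8=C9 with its oxygenated carbon is carried through unchanged. In these respects it surpasses the chosen route.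
- Against: the tether between alkyne and alkene has five atoms, so the second ring is seven-membered. The intramolecular Pauson–Khand reaction is poorly suited to this outside allenic or conformationally locked cases. The alkene partner is 1,1-disubstituted and must become a quaternary centre, which slows insertion, and the alkyne carries a branched substituent. Enantioselective variants are established for simpler 1,6-enynes. Afterwards the C3 ketone must be removed from a conjugated enone without moving C4=C5.
- Comparison: three independent demands are placed on one unproven step. The chosen strategy gives up convergency for a sequence in which every step has a known counterpart.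

Key step: step 4

## Route

Assumption: the (5aS,10bR) antipode of the aminoindanol-derived triazolium salt is taken to deliver the (3aR,7aS) dione 10. Should the sense of induction be the opposite, the (5aR,10bS) salt is used with no other change.

Step 1
Reactants: 1 2,6-dimethylhept-5-enal (racemic); 2 but-3-en-2-one
Product: 5 4-methyl-4-(4-methylpent-3-en-1-yl)cyclohex-2-en-1-one (racemic), via enamine 3 (not isolated), via keto aldehyde 4 (not isolated)
Conditions: pyrrolidine, toluene, reflux (Dean–Stark); then 2, 0 → 23 °C; then AcOH, NaOAc, H2O, reflux
Reagents that add atoms: none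
Why: Stork enamine Michael addition of the α-branched aldehyde to the enone, followed by hydrolysis and intramolecular aldol condensation (Robinson annulation), is the standard entry to 4,4-disubstituted cyclohexenones; the buffered acid spares the trisubstituted alkene, and the racemic quaternary centre of 5 is of no consequence because step 2 makes it prochiral.

Step 2
Reactants: 5 4-methyl-4-(4-methylpent-3-en-1-yl)cyclohex-2-en-1-one
Product: 7 4-methyl-4-(4-methylpent-3-en-1-yl)cyclohexa-2,5-dien-1-one, via silyl dienol ether 6 (not isolated)
Conditions: Me3SiOTf, Et3N, CH2Cl2, 0 °C; then Pd(OAc)2, MeCN, 23 °C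
Reagents that add atoms: none
Why: Saegusa–Ito oxidation: because the methyl-bearing ring carbon is quaternary, soft enolisation can only take place on the saturated α' side, and Pd(OAc)2 converts the resulting 2-silyloxydiene into the cross-conjugated dienone by β-hydride elimination from the oxa-π-allyl complex of divalent palladium; the isolated trisubstituted alkene is inert under these conditions.

Step 3
Reactants: 7 4-methyl-4-(4-methylpent-3-en-1-yl)cyclohexa-2,5-dien-1-one
Product: 9 3-(1-methyl-4-oxocyclohexa-2,5-dien-1-yl)propanal, via ozonide 8 (not isolated)
Conditions: O3, CH2Cl2, −78 °C (Sudan Red 7B end point); then PPh3, −78 → 23 °C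
Reagents that add atoms: ozone, [O-][O+]=O
Why: Ozonolysis: electrophilic ozone attacks the electron-rich trisubstituted alkene far faster than the electron-poor dienone alkenes, the indicator dye marks the end point after one equivalent, and PPh3 reduces the ozonide to the aldehyde with loss of acetone.

Step 4
Reactants: 9 3-(1-methyl-4-oxocyclohexa-2,5-dien-1-yl)propanal
Product: 10 (3aR,7aS)-3a-methyl-2,3,7,7a-tetrahydro-1H-indene-1,6(3aH)-dione (cis-fused; C4 ketone and C8 enone in daucane numbering)
Conditions: (5aS,10bR)-2-(pentafluorophenyl)-5a,10b-dihydro-4H,6H-indeno[2,1-b][1,2,4]triazolo[4,3-d][1,4]oxazin-2-ium tetrafluoroborate (10 mol %), KN(SiMe3)2 (10 mol %), toluene, 23 °C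
Reagents that add atoms: none
Why: Deprotonation of the triazolium salt gives the carbene, which adds to the aldehyde carbon C4 of 9, and proton transfer forms the nucleophilic enaminol (Breslow intermediate), an acyl anion equivalent. This adds in 5-exo-trig fashion to the β-carbon C5 of one of the two enone arms; proton transfer to C6 and collapse of the tetrahedral intermediate release the C4 ketone and the carbene (intramolecular Stetter reaction). The closest known reaction type is the carbene-catalysed enantioselective Stetter desymmetrisation of 4,4-disubstituted cyclohexadienones that carry a tethered aldehyde. The cyclopentanone is closed through the new C4–C5 bond, and because the tether C2–C3–C4 can reach C5 only from the face of the dienone on which it hangs, the C5 hydrogen ends up cis to the C1 methyl group (cis fusion, substrate control). The absolute configuration at C1 is set by the choice between the two enantiotopic arms, which the aminoindanol backbone and the N-aryl group of the catalyst control by shielding one face of the enaminol. The step needs this enantiotopic-group selectivity and chemoselectivity for conjugate addition over aldol or benzoin pathways of the enolisable aldehyde; the fast five-membered closure, the electrophilicity of the dienone and the low base loading secure the latter. C1 is quaternary and cannot epimerise, and C5, although epimerisable, is removed later as C4=C5.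

Step 5
Reactants: 10 (3aR,7aS)-3a-methyl-2,3,7,7a-tetrahydro-1H-indene-1,6(3aH)-dione
Product: 11 (3a'R,7a'S)-3a'-methyl-2',3',3a',7a'-tetrahydrospiro[[1,3]dioxolane-2,1'-inden]-6'(7'H)-one (C4 dioxolane; C8 enone intact)
Conditions: Me3SiOCH2CH2OSiMe3, Me3SiOTf (5 mol %), CH2Cl2, −78 → −20 °C; pyridine quench
Reagents that add atoms: 1,2-bis(trimethylsilyloxy)ethane, C[Si](C)(C)OCCO[Si](C)(C)C
Why: Noyori ketalisation: under Me3SiOTf catalysis at low temperature saturated ketones are ketalised much faster than conjugated enones, and this enone has no γ-hydrogen and cannot escape into a deconjugated ketal, so only the C4 cyclopentanone is masked; C5 may epimerise, but the cis fusion is the stable one and the centre is removed later.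

Step 6
Reactants: 11 (3a'R,7a'S)-3a'-methyl-2',3',3a',7a'-tetrahydrospiro[[1,3]dioxolane-2,1'-inden]-6'(7'H)-one
Product: 13 trimethyl{[(3a'R,7a'S)-3a'-methyl-2',3',3a',7a'-tetrahydrospiro[[1,3]dioxolane-2,1'-inden]-6'-yl]oxy}silane (2-silyloxydiene C6=C8–C9=C10), via lithium dienolate 12 (not isolated)
Conditions: LiN(iPr)2, THF, −78 °C; then Me3SiCl, Et3N, −78 → 0 °C
Reagents that add atoms: chlorotrimethylsilane, C[Si](C)(C)Cl
Why: Kinetic deprotonation of the enone can only occur at the α' carbon C6 (the γ carbon C1 is quaternary and C4 is masked), giving the cross-conjugated lithium dienolate, which is silylated on oxygen.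

Step 7
Reactants: 13 trimethyl{[(3a'R,7a'S)-3a'-methyl-2',3',3a',7a'-tetrahydrospiro[[1,3]dioxolane-2,1'-inden]-6'-yl]oxy}silane
Product: 14 siloxycyclopropane formed by methylene transfer to C6=C8 of 13 (new carbon C7 bridging C6 and C8; C1 and C5 unchanged; epimer pair at the cyclopropane)
Conditions: Et2Zn, CH2I2, CH2Cl2, 0 → 23 °C
Reagents that add atoms: diiodomethane, ICI
Why: Simmons–Smith cyclopropanation in the Furukawa variant: the electrophilic zinc carbenoid reacts at the electron-rich silyl enol ether double bond C6=C8 in preference to the neutral C9=C10 next to the quaternary carbon; the two new stereocentres are cis by necessity and both are destroyed in step 8, so the face of attack does not matter.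

Step 8
Reactants: 14 siloxycyclopropane
Product: 15 (3a'R)-8'-chloro-3a'-methyl-2',3',3a',7',8',8a'-hexahydrospiro[[1,3]dioxolane-2,1'-azulen]-6'-one (seven-membered enone; chlorine on C6; C5 as in 11; epimer pair at C6)
Conditions: FeCl3 (anhydrous), DMF, 0 → 23 °C
Reagents that add atoms: iron trichloride, Cl[Fe](Cl)Cl
Why: Saegusa–Ito oxidative ring opening: one-electron oxidation of the siloxycyclopropane by trivalent iron and β-scission of the internal C6–C8 bond give the ring-enlarged β-keto radical at C6 (secondary, and therefore favoured over the primary radical from external cleavage), which takes chlorine from a second FeCl3; DMF tempers the Lewis acidity, so the dioxolane is expected to survive.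

Step 9
Reactants: 15 chloro enone
Product: 16 (3a'R,8a'S)-3a'-methyl-2',3',3a',7',8',8a'-hexahydrospiro[[1,3]dioxolane-2,1'-azulen]-6'-one (cycloheptenone; C8 ketone; C9=C10)
Conditions: Bu3SnH, 2,2'-azobis(2-methylpropionitrile) (cat.), toluene, 90 °C
Reagents that add atoms: none
Why: Radical chain dehalogenation: the stannyl radical abstracts the secondary chlorine and the C6 radical is reduced by Bu3SnH; cyclisation of this radical onto C9=C10 would be 4-exo or 5-endo and its 3-exo addition to the C8 carbonyl is reversible, so simple reduction is expected.

Step 10
Reactants: 16 cycloheptenone ketal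
Product: 18 (3a'R,8a'S)-3a'-methyl-2',3',3a',4',7',8',8a'-heptahydrospiro[[1,3]dioxolane-2,1'-azulen]-6'-yl trifluoromethanesulfonate (enol triflate; C8=C9), via lithium enolate 17 (not isolated)
Conditions: Li, NH3(l)/THF, tBuOH (1 equiv), −78 °C; isoprene; NH3 evaporated; then PhNTf2, THF, −78 → 0 °C
Reagents that add atoms: N-phenylbis(trifluoromethanesulfonimide), O=S(=O)(N(c1ccccc1)S(=O)(=O)C(F)(F)F)C(F)(F)F
Why: Dissolving-metal reduction of the enone puts hydrogen on C10 and leaves the lithium enolate with its double bond fixed at C8=C9, so the position of the former enone alkene dictates the regiochemistry of the enol triflate on trapping with PhNTf2; the dioxolane is inert to Li/NH3.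

Step 11
Reactants: 18 enol triflate
Product: 19 methyl (3a'R,8a'S)-3a'-methyl-2',3',3a',4',7',8',8a'-heptahydrospiro[[1,3]dioxolane-2,1'-azulene]-6'-carboxylate
Conditions: Pd(OAc)2 (5 mol %), PPh3 (10 mol %), Et3N, CO (1 atm), MeOH/DMF, 40 °C
Reagents that add atoms: carbon monoxide, [C-]#[O+]; methanol, CO
Why: Palladium-catalysed alkoxycarbonylation of an enol triflate: oxidative addition to zerovalent palladium, CO insertion and methanolysis of the acylpalladium species install C14 as the methyl ester without moving the C8=C9 double bond.

Step 12
Reactants: 19 ketal ester
Product: 20 methyl (3aS,8aR)-8a-methyl-3-oxo-1,2,3,3a,4,5,8,8a-octahydroazulene-6-carboxylate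
Conditions: 1 M aq. HCl, THF, 23 °C
Reagents that add atoms: water, O
Why: Acid-catalysed hydrolysis of the dioxolane unmasks the C4 ketone; the conjugated ester and the C8=C9 alkene are stable to dilute aqueous acid, and any epimerisation at C5 is without consequence.

Step 13
Reactants: 20 keto ester
Product: 21 methyl (3S,3aS,8aR)-3-hydroxy-8a-methyl-3-(propan-2-yl)-1,2,3,3a,4,5,8,8a-octahydroazulene-6-carboxylate (isopropyl cis to the C5 hydrogen; the C4 epimer is equally serviceable)
Conditions: iPrMgCl, CeCl3 (anhydrous), THF, −78 → −40 °C; aq. NH4Cl
Reagents that add atoms: isopropylmagnesium chloride, CC(C)[Mg]Cl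
Why: Organocerium 1,2-addition (Imamoto conditions): the weakly basic, oxophilic cerium reagent adds to the enolisable, hindered cyclopentanone while enolisation and β-hydride reduction are suppressed, and at low temperature the methyl ester is not attacked; addition anti to the C5–C6 bond is expected, but either C4 epimer serves because the centre becomes sp2 in step 14.

Step 14
Reactants: 21 tertiary alcohol
Product: 22 methyl (8aR)-8a-methyl-3-(propan-2-yl)-1,2,4,5,8,8a-hexahydroazulene-6-carboxylate
Conditions: TsOH·H2O (cat.), benzene, 50 °C
Reagents that add atoms: none
Why: Acid-catalysed dehydration through the tertiary C4 cation under equilibrating conditions (E1): loss of the C5 proton gives the tetrasubstituted endocyclic alkene, which is expected to be favoured over the isopropylidene isomer (allylic strain with the C5 substituents) and over the trisubstituted C3=C4 isomer; the C8=C9 alkene is deactivated toward protonation by the ester, and the C5 stereocentre disappears here.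

Step 15
Reactants: 22 diene ester
Product: 23 [(8aR)-8a-methyl-3-(propan-2-yl)-1,2,4,5,8,8a-hexahydroazulen-6-yl]methanol
Conditions: iBu2AlH, CH2Cl2, −78 → 0 °C; aq. potassium sodium tartrate
Reagents that add atoms: none
Why: 1,2-Reduction of the conjugated methyl ester by iBu2AlH gives the primary allylic alcohol; the two unactivated alkenes are untouched.

Step 16
Reactants: 23 [(8aR)-8a-methyl-3-(propan-2-yl)-1,2,4,5,8,8a-hexahydroazulen-6-yl]methanol; 24 4-hydroxy-3-methoxybenzoic acid (vanillic acid)
Product: 25 [(8aR)-8a-methyl-3-(propan-2-yl)-1,2,4,5,8,8a-hexahydroazulen-6-yl]methyl 4-hydroxy-3-methoxybenzoate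
Conditions: PPh3, diisopropyl azodicarboxylate, THF, 0 → 23 °C
Reagents that add atoms: none
Why: Mitsunobu esterification: the carboxyl group of 24 is far more acidic than its phenol, so the carboxylate is the nucleophile that displaces the primary allylic oxyphosphonium ion and the phenol needs no protection; C14 is not a stereocentre.

## Compound list

1 | 2,6-dimethylhept-5-enal (racemic) | CC(C)=CCCC(C)C=O | starting material
2 | but-3-en-2-one | CC(=O)C=C | starting material
3 | 1-(2,6-dimethylhepta-1,5-dien-1-yl)pyrrolidine (enamine, mixture of alkene isomers) | CC(C)=CCCC(C)=CN1CCCC1 | intermediate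
4 | 2-methyl-2-(4-methylpent-3-en-1-yl)-5-oxohexanal (racemic) | CC(C)=CCCC(C)(C=O)CCC(C)=O | intermediate
5 | 4-methyl-4-(4-methylpent-3-en-1-yl)cyclohex-2-en-1-one (racemic) | CC(C)=CCCC1(C)CCC(=O)C=C1 | intermediate
6 | trimethyl{[4-methyl-4-(4-methylpent-3-en-1-yl)cyclohexa-1,5-dien-1-yl]oxy}silane (racemic) | CC(C)=CCCC1(C)CC=C(O[Si](C)(C)C)C=C1 | intermediate
7 | 4-methyl-4-(4-methylpent-3-en-1-yl)cyclohexa-2,5-dien-1-one (achiral) | CC(C)=CCCC1(C)C=CC(=O)C=C1 | intermediate
8 | 4-[2-(5,5-dimethyl-1,2,4-trioxolan-3-yl)ethyl]-4-methylcyclohexa-2,5-dien-1-one (ozonide, racemic) | CC1(C)OOC(CCC2(C)C=CC(=O)C=C2)O1 | intermediate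
9 | 3-(1-methyl-4-oxocyclohexa-2,5-dien-1-yl)propanal (achiral) | O=CCCC1(C)C=CC(=O)C=C1 | intermediate
10 | (3aR,7aS)-3a-methyl-2,3,7,7a-tetrahydro-1H-indene-1,6(3aH)-dione (cis-fused) | O=C1CC[C@]2(C)C=CC(=O)C[C@H]12 | intermediate
11 | (3a'R,7a'S)-3a'-methyl-2',3',3a',7a'-tetrahydrospiro[[1,3]dioxolane-2,1'-inden]-6'(7'H)-one | C13(OCCO3)CC[C@]2(C)C=CC(=O)C[C@H]12 | intermediate
12 | lithium (3a'R,7a'S)-3a'-methyl-2',3',3a',7a'-tetrahydrospiro[[1,3]dioxolane-2,1'-inden]-6'-olate (cross-conjugated dienolate) | C13(OCCO3)CC[C@]2(C)C=CC([O-])=C[C@H]12.[Li+] | intermediate
13 | trimethyl{[(3a'R,7a'S)-3a'-methyl-2',3',3a',7a'-tetrahydrospiro[[1,3]dioxolane-2,1'-inden]-6'-yl]oxy}silane | C13(OCCO3)CC[C@]2(C)C=CC(O[Si](C)(C)C)=C[C@H]12 | intermediate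
14 | siloxycyclopropane: trimethylsilyl ether of the bicyclo[4.1.0]hept-4-en-1-ol formed by bridging C6 and C8 of 13 with C7 (C1 and C5 as in 13; epimer pair at C6/C8, cis-fused cyclopropane) | C13(OCCO3)CC[C@]2(C)C=CC4(O[Si](C)(C)C)CC4[C@H]12 | intermediate
15 | (3a'R)-8'-chloro-3a'-methyl-2',3',3a',7',8',8a'-hexahydrospiro[[1,3]dioxolane-2,1'-azulen]-6'-one (C5 as in 11; epimer pair at the chlorine-bearing C6) | C13(OCCO3)CC[C@]2(C)C=CC(=O)CC(Cl)[C@H]12 | intermediate
16 | (3a'R,8a'S)-3a'-methyl-2',3',3a',7',8',8a'-hexahydrospiro[[1,3]dioxolane-2,1'-azulen]-6'-one | C13(OCCO3)CC[C@]2(C)C=CC(=O)CC[C@H]12 | intermediate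
17 | lithium enolate of the C10-reduced ketone (enolate double bond C8=C9; C1 R, C5 S) | C13(OCCO3)CC[C@]2(C)CC=C([O-])CC[C@H]12.[Li+] | intermediate
18 | (3a'R,8a'S)-3a'-methyl-2',3',3a',4',7',8',8a'-heptahydrospiro[[1,3]dioxolane-2,1'-azulen]-6'-yl trifluoromethanesulfonate | C13(OCCO3)CC[C@]2(C)CC=C(OS(=O)(=O)C(F)(F)F)CC[C@H]12 | intermediate
19 | methyl (3a'R,8a'S)-3a'-methyl-2',3',3a',4',7',8',8a'-heptahydrospiro[[1,3]dioxolane-2,1'-azulene]-6'-carboxylate | C13(OCCO3)CC[C@]2(C)CC=C(C(=O)OC)CC[C@H]12 | intermediate
20 | methyl (3aS,8aR)-8a-methyl-3-oxo-1,2,3,3a,4,5,8,8a-octahydroazulene-6-carboxylate | O=C1CC[C@]2(C)CC=C(C(=O)OC)CC[C@H]12 | intermediate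
21 | methyl (3S,3aS,8aR)-3-hydroxy-8a-methyl-3-(propan-2-yl)-1,2,3,3a,4,5,8,8a-octahydroazulene-6-carboxylate | O[C@]1(C(C)C)CC[C@]2(C)CC=C(C(=O)OC)CC[C@H]12 | intermediate
22 | methyl (8aR)-8a-methyl-3-(propan-2-yl)-1,2,4,5,8,8a-hexahydroazulene-6-carboxylate | COC(=O)C1=CC[C@@]2(C)CCC(C(C)C)=C2CC1 | intermediate
23 | [(8aR)-8a-methyl-3-(propan-2-yl)-1,2,4,5,8,8a-hexahydroazulen-6-yl]methanol | OCC1=CC[C@@]2(C)CCC(C(C)C)=C2CC1 | intermediate
24 | 4-hydroxy-3-methoxybenzoic acid (vanillic acid) | COc1cc(C(=O)O)ccc1O | starting material
25 | [(8aR)-8a-methyl-3-(propan-2-yl)-1,2,4,5,8,8a-hexahydroazulen-6-yl]methyl 4-hydroxy-3-methoxybenzoate | COc1cc(C(=O)OCC2=CC[C@@]3(C)CCC(C(C)C)=C3CC2)ccc1O | target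

## Step count and least certain steps

Total: 16 steps. Longest linear sequence: 16 steps, from 1 to 25; 24 is used as purchased in the last step.

**Step 4 (key step).** The most likely failure is incomplete discrimination between the two enantiotopic enone arms, because the all-carbon tether is flexible and the catalyst must distinguish the arms through contacts remote from C1. Base-induced aldol self-condensation of the enolisable aldehyde may also consume substrate before the carbene engages it. Fallback: setting out from 9, the ring is closed with an achiral carbene precursor (3-benzyl-5-(2-hydroxyethyl)-4-methylthiazolium chloride, Et3N, ethanol, 70 °C). This should give 10 as the racemate, that is, together with its mirror image, the (3aS,7aR)-dione F1. Ketalisation of the C4 ketone of the mixture with (1R,2R)-1,2-diphenylethane-1,2-diol (TsOH·H2O, benzene, Dean–Stark) should give the diastereomeric dioxolanes, the (3a'R,7a'S)-ketal F2 and the (3a'S,7a'R)-ketal F3. These are separated by crystallisation or chromatography, and hydrolysis of F2 (aq. HCl, THF) comes back to the route at 10.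

**Step 9.** Chlorine abstraction from a secondary chloride is slow, so addition of the stannyl radical to the enone carbonyl (leading to loss of C9=C10 by conjugate reduction) and thermal loss of HCl toward the cross-conjugated dienone can compete. Fallback: setting out from 14, the silyl ether is cleaved (Bu4NF buffered with AcOH, THF, 0 °C) to the cyclopropanol F4. F4 is oxidised with manganese tris(pyridine-2-carboxylate), Mn(O2CC5H4N)3, in DMF at 0 °C in the presence of Bu3SnH. The β-keto radical formed by ring opening at trivalent manganese is then reduced directly by the stannane, without a chloride intermediate and without a tin radical chain. This comes back to the route at 16.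

**Step 13.** Enolisation of the hindered cyclopentanone by the branched nucleophile, or hydride transfer from it, would return or reduce 20, and warming to force conversion invites attack on the ester. Fallback: setting out from 20, the flatter and less basic isopropenyl nucleophile (isopropenylmagnesium bromide, CeCl3, THF, −78 °C) should give the isopropenyl carbinol F5. Hydrogenation over RhCl(PPh3)3 (H2, benzene) reduces the 1,1-disubstituted alkene in preference to the trisubstituted conjugated one and comes back to the route at 21.

**Step 14.** Proton loss from the C4 cation toward the isopropyl group or toward C3 would give regioisomeric alkenes, and prolonged acid exposure could carry the cation on to hydride and methyl shifts at the quaternary carbon. Fallback: setting out from 20 and bypassing 21, triflation under conditions that favour the more substituted enol (Tf2O, 2,6-di-tert-butyl-4-methylpyridine, CH2Cl2) should give the C4 enol triflate F6 with the double bond at C4=C5. Iron-catalysed cross-coupling with iPrMgCl (Fe(acac)3, THF/N-methylpyrrolidone, −30 °C), which tolerates the ester, comes back to the route at 22.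

**Step 16.** Alkylation of the phenol oxygen in place of the carboxylate, or allylic transposition and elimination of the oxyphosphonium ion, would lower the return of the last step. Fallback: setting out from 24, acetylation (Ac2O, pyridine) gives 4-acetoxy-3-methoxybenzoic acid F7. This is converted with (COCl)2 and catalytic DMF into 4-acetoxy-3-methoxybenzoyl chloride F8. Acylation of 23 (pyridine, 4-(dimethylamino)pyridine, CH2Cl2, 0 °C) gives the O-acetylated ester F9. Selective aminolysis of the aryl acetate with pyrrolidine (CH2Cl2, 0 °C) comes back to the route at 25.

## Further compounds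

F1 | step 4 | (3aS,7aR)-3a-methyl-2,3,7,7a-tetrahydro-1H-indene-1,6(3aH)-dione (mirror image of 10) | O=C1CC[C@@]2(C)C=CC(=O)C[C@@H]12
F2 | step 4 | (3a'R,4R,5R,7a'S)-3a'-methyl-4,5-diphenyl-2',3',3a',7a'-tetrahydrospiro[[1,3]dioxolane-2,1'-inden]-6'(7'H)-one | C13(O[C@H](c4ccccc4)[C@@H](c4ccccc4)O3)CC[C@]2(C)C=CC(=O)C[C@H]12
F3 | step 4 | (3a'S,4R,5R,7a'R)-3a'-methyl-4,5-diphenyl-2',3',3a',7a'-tetrahydrospiro[[1,3]dioxolane-2,1'-inden]-6'(7'H)-one | C13(O[C@H](c4ccccc4)[C@@H](c4ccccc4)O3)CC[C@@]2(C)C=CC(=O)C[C@@H]12
F4 | step 9 | cyclopropanol from desilylation of 14 (C1 and C5 as in 14; epimer pair at C6/C8) | C13(OCCO3)CC[C@]2(C)C=CC4(O)CC4[C@H]12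
F5 | step 13 | methyl (3R,3aS,8aR)-3-hydroxy-8a-methyl-3-(prop-1-en-2-yl)-1,2,3,3a,4,5,8,8a-octahydroazulene-6-carboxylate | O[C@]1(C(C)=C)CC[C@]2(C)CC=C(C(=O)OC)CC[C@H]12
F6 | step 14 | methyl (8aR)-8a-methyl-3-{[(trifluoromethyl)sulfonyl]oxy}-1,2,4,5,8,8a-hexahydroazulene-6-carboxylate | COC(=O)C1=CC[C@@]2(C)CCC(OS(=O)(=O)C(F)(F)F)=C2CC1
F7 | step 16 | 4-acetoxy-3-methoxybenzoic acid | COc1cc(C(=O)O)ccc1OC(C)=O
F8 | step 16 | 4-acetoxy-3-methoxybenzoyl chloride | COc1cc(C(Cl)=O)ccc1OC(C)=O
F9 | step 16 | [(8aR)-8a-methyl-3-(propan-2-yl)-1,2,4,5,8,8a-hexahydroazulen-6-yl]methyl 4-acetoxy-3-methoxybenzoate | COc1cc(C(=O)OCC2=CC[C@@]3(C)CCC(C(C)C)=C3CC2)ccc1OC(C)=O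
A1 | alternative 1 | 1-[4-(tert-butyldimethylsilyloxy)butyl]-5-[2-(tert-butyldimethylsilyloxy)ethyl]bicyclo[3.1.0]hexan-2-ol (methylene bridge syn to the hydroxyl; C1 of the daucane as in the target) | O[C@H]1CC[C@@]2(CCO[Si](C)(C)C(C)(C)C)C[C@@]12CCCCO[Si](C)(C)C(C)(C)C
A2 | alternative 1 | 2-[4-(tert-butyldimethylsilyloxy)butyl]-3-[2-(tert-butyldimethylsilyloxy)ethyl]cyclopent-2-en-1-ol (single enantiomer, carbinol as in A1) | O[C@H]1CCC(CCO[Si](C)(C)C(C)(C)C)=C1CCCCO[Si](C)(C)C(C)(C)C
A3 | alternative 2 | methyl (8aR)-8a-methyl-3-oxo-1,2,3,5,8,8a-hexahydroazulene-6-carboxylate | COC(=O)C1=CC[C@@]2(C)CCC(=O)C2=CC1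
A4 | alternative 2 | methyl 2-diazobut-3-enoate | COC(=O)C(=[N+]=[N-])C=C
A5 | alternative 2 | 2-ethenyl-3-methylcyclopent-2-en-1-one | C=CC1=C(C)CCC1=O
A6 | alternative 3 | bicyclo[5.3.0]decadienone with C3 ketone, C4=C5 bearing isopropyl on C4, C8=C9 bearing tert-butyldimethylsilyloxymethyl on C8, C1 as in the target | O=C1C[C@]2(C)CC=C(CO[Si](C)(C)C(C)(C)C)CCC2=C1C(C)C
A7 | alternative 3 | tert-butyldimethylsilyl ether of (2E)-5-methyl-2-(5-methylhex-3-yn-1-yl)hexa-2,5-dien-1-ol (C7 and C10 cis on C8=C9) | CC(C)C#CCC/C(CO[Si](C)(C)C(C)(C)C)=C\CC(C)=C
A8 | alternative 3 | carbon monoxide | [C-]#[O+]
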